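**Retrosynthetic overview**
1. The plan rests on ring B. The ring D oxygen (chroman O1) is bound to C8a (C4' of flavone 1). Of the two carbons ortho to it, C8 (C3') already carries C8'' of the apigenin unit (flavone 2). C4a (C5') is therefore the only carbon that a sigmatropic shift from this oxygen can use productively.
2. Ring D is made last: 21 <= hydrogenation/hydrogenolysis of pentabenzyl chromene 19 <= propargyl Claisen, [1,5]-H shift and oxa-6π cascade of 1,1-dimethylpropargyl ether 15 (forms C4-C4a and O1-C2) <= phenol 13 + chloride 14.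
3. 13 <= acid closure of diketone 11 (the pyranone of flavone 1 closes and the MOM group falls in the same pot) <= Claisen condensation of biaryl ester 10 with acetophenone 2.
4. 10 <= Suzuki-Miyaura coupling (C3'-C8'' bond) of 8-iodoflavone 6 with ring B boronate 9; 6 <= iodoacetophenone 3 + ester 4 (Claisen condensation, cyclodehydration).
5. Order of ring formation: pyranone of flavone 2, then the biaryl bond, then the pyranone of flavone 1, then ring D.

Key step: step 11

Assumption: the target SMILES carries no descriptor for the C8(chroman)-C8'' biaryl axis and has no stereocentre, so no axial configuration is controlled and all biaryls are handled as racemic or interconverting rotamers.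

Step 1
Reactants: 1 2,4,6-trihydroxyacetophenone
Product: 2 1-[2,4-bis(benzyloxy)-6-hydroxyphenyl]ethanone
Conditions: BnBr (2.05 equiv), K2CO3 (2.2 equiv), DMF, 0 °C to rt
Reagents that add atoms: benzyl bromide, BrCc1ccccc1
Why: The Williamson etherification should stop at the dibenzyl stage because the last phenol is held in a hydrogen bond to the acetyl carbonyl and is by far the poorest nucleophile.

Step 2
Reactants: 2 1-[2,4-bis(benzyloxy)-6-hydroxyphenyl]ethanone
Product: 3 1-[4,6-bis(benzyloxy)-2-hydroxy-3-iodophenyl]ethanone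
Conditions: NIS (1.0 equiv), TFA (10 mol %), MeCN-CH2Cl2, 0 °C, dark
Reagents that add atoms: N-iodosuccinimide, O=C1CCC(=O)N1I
Why: Electrophilic aromatic iodination should go to C3, the site where 2-hydroxy-4,6-dialkoxyacetophenones are known to halogenate, because it is ortho to the free OH and less crowded than C5 between two benzyloxy groups.

Step 3
Reactants: 3 1-[4,6-bis(benzyloxy)-2-hydroxy-3-iodophenyl]ethanone; 4 methyl 4-(benzyloxy)benzoate
Product: 5 1-[4,6-bis(benzyloxy)-2-hydroxy-3-iodophenyl]-3-[4-(benzyloxy)phenyl]propane-1,3-dione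
Conditions: 4 (1.5 equiv), NaH (4 equiv), DMF, 0 °C to rt; cold 1 M HCl quench
Reagents that add atoms: none
Why: In this crossed Claisen condensation the phenoxide-enolate dianion of 3 is acylated by the non-enolisable ester and the equilibrium is pulled by deprotonation of the diketone, a process established for 3-substituted 2-hydroxy-4,6-dialkoxyacetophenones with methyl benzoates and harmless to the aryl iodide.

Step 4
Reactants: 5 1-[4,6-bis(benzyloxy)-2-hydroxy-3-iodophenyl]-3-[4-(benzyloxy)phenyl]propane-1,3-dione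
Product: 6 5,7-bis(benzyloxy)-2-[4-(benzyloxy)phenyl]-8-iodo-4H-chromen-4-one
Conditions: p-TsOH·H2O (20 mol %), toluene, 90 °C
Reagents that add atoms: none
Why: Acid-catalysed cyclodehydration, the closing step of a Baker-Venkataraman-type flavone synthesis, can use only the one free phenol, which fixes iodine at C8, and the non-nucleophilic sulfonate spares the benzyl ethers.

Step 5
Reactants: 7 methyl 4-hydroxy-3-iodobenzoate
Product: 8 methyl 3-iodo-4-(methoxymethoxy)benzoate
Conditions: MOMCl (1.3 equiv), i-Pr2NEt (1.5 equiv), CH2Cl2, 0 °C to rt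
Reagents that add atoms: chloromethyl methyl ether, COCCl
Why: O-Alkylation of the acidic phenol (MOM protection) gives an acetal that is inert to palladium catalysis and strong base and is orthogonal to benzyl ethers.

Step 6
Reactants: 8 methyl 3-iodo-4-(methoxymethoxy)benzoate
Product: 9 methyl 4-(methoxymethoxy)-3-(4,4,5,5-tetramethyl-1,3,2-dioxaborolan-2-yl)benzoate
Conditions: B2pin2 (1.2 equiv), PdCl2(dppf)·CH2Cl2 (3 mol %), KOAc (3 equiv), 1,4-dioxane, 85 °C
Reagents that add atoms: bis(pinacolato)diboron, CC1(C)OB(OC1(C)C)B1OC(C)(C)C(C)(C)O1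
Why: Miyaura borylation of an ester-bearing aryl iodide is routine, and KOAc is too weak a base to trigger coupling of the product with unreacted iodide.

Step 7
Reactants: 6 5,7-bis(benzyloxy)-2-[4-(benzyloxy)phenyl]-8-iodo-4H-chromen-4-one; 9 methyl 4-(methoxymethoxy)-3-(4,4,5,5-tetramethyl-1,3,2-dioxaborolan-2-yl)benzoate
Product: 10 methyl 3-{5,7-bis(benzyloxy)-2-[4-(benzyloxy)phenyl]-4-oxo-4H-chromen-8-yl}-4-(methoxymethoxy)benzoate
Conditions: Pd(OAc)2 (5 mol %), SPhos (10 mol %), K3PO4 (3 equiv), toluene-H2O (10:1), 90 °C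
Reagents that add atoms: none
Why: In this Suzuki-Miyaura coupling boron sits on ring B, where only one ortho group flanks it and protodeboronation is slow, the iodide sits on the doubly flanked C8, and the bulky electron-rich phosphine is suited to tri-ortho-substituted biaryls, while ester, MOM and benzyl groups are inert.

Step 8
Reactants: 10 methyl 3-{5,7-bis(benzyloxy)-2-[4-(benzyloxy)phenyl]-4-oxo-4H-chromen-8-yl}-4-(methoxymethoxy)benzoate; 2 1-[2,4-bis(benzyloxy)-6-hydroxyphenyl]ethanone
Product: 11 1-[2,4-bis(benzyloxy)-6-hydroxyphenyl]-3-(3-{5,7-bis(benzyloxy)-2-[4-(benzyloxy)phenyl]-4-oxo-4H-chromen-8-yl}-4-(methoxymethoxy)phenyl)propane-1,3-dione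
Conditions: 2 (2 equiv), NaH (6 equiv), DMF, 0 °C to rt; cold 1 M HCl to pH 5
Reagents that add atoms: none
Why: This is the crossed Claisen condensation of step 3 with the cheap ketone in excess, the ester lies meta to the biaryl bond and is unhindered, and any reversible base-induced opening of the pyranone of flavone 2 could reclose in step 9 only through the same oxygen.

Step 9
Reactants: 11 1-[2,4-bis(benzyloxy)-6-hydroxyphenyl]-3-(3-{5,7-bis(benzyloxy)-2-[4-(benzyloxy)phenyl]-4-oxo-4H-chromen-8-yl}-4-(methoxymethoxy)phenyl)propane-1,3-dione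
Product: 13 5,7,5'',7'',4'''-penta-O-benzylamentoflavone (free 4'-OH), via MOM-protected pentabenzyl biflavone 12 (not isolated)
Conditions: p-TsOH·H2O (0.5 equiv), MeOH-THF (1:2), 55 °C
Reagents that add atoms: none
Why: Acid-catalysed cyclodehydration of the ortho-hydroxyaryl 1,3-diketone closes the pyranone of flavone 1 through its only free phenol, and the same acid in methanol transacetalises the MOM ether, so the acid lability of MOM, which would forbid closing flavone 1 before the coupling, here saves a separate deprotection, while the non-nucleophilic counter-ion spares the benzyl ethers.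

Step 10
Reactants: 13 5,7,5'',7'',4'''-penta-O-benzylamentoflavone (free 4'-OH); 14 3-chloro-3-methylbut-1-yne
Product: 15 4'-O-(2-methylbut-3-yn-2-yl)-5,7,5'',7'',4'''-penta-O-benzylamentoflavone
Conditions: 14 (3 equiv), CuCl2·2H2O (5 mol %), DBU (3 equiv), MeCN-CH2Cl2, 0 °C to rt
Reagents that add atoms: none
Why: In this copper-catalysed propargylic etherification the copper acetylide of 14 loses chloride to a linear copper allenylidene, whose planar dimethyl-bearing carbon is captured by the DBU phenoxide of the only free and rather acidic phenol (para to a pyranone), a process that tolerates one ortho substituent.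

Step 11
Reactants: 15 4'-O-(2-methylbut-3-yn-2-yl)-5,7,5'',7'',4'''-penta-O-benzylamentoflavone
Product: 19 5,7-bis(benzyloxy)-8-{6-[5,7-bis(benzyloxy)-4-oxo-4H-chromen-2-yl]-2,2-dimethyl-2H-chromen-8-yl}-2-[4-(benzyloxy)phenyl]-4H-chromen-4-one, via allenyl dienone 16 (not isolated), via ortho-allenylphenol 17 (not isolated), via ortho-quinone methide 18 (not isolated)
Conditions: PhNEt2 (degassed, 0.05 M), 190 °C, Ar, sealed tube
Reagents that add atoms: none
Why: Heating starts an aromatic propargyl Claisen rearrangement in which the [3,3] shift breaks the O-CMe2 bond and joins the terminal alkyne carbon to C5' of ring B (the chroman C4-C4a bond), giving allenyl dienone 16, which the amine solvent helps to enolise to ortho-allenylphenol 17. A [1,5] hydrogen shift from the phenolic OH to the central allene carbon then gives the Z-configured ortho-quinone methide 18, and a thermally allowed disrotatory oxa-6π electrocyclization bonds the carbonyl oxygen to the CMe2 terminus (O1-C2), which closes the six-membered ring D and restores the aromaticity of ring B. The closest known reaction type is the thermal conversion of aryl 1,1-dimethylpropargyl ethers into 2,2-dimethyl-2H-chromenes in N,N-diethylaniline, which is helped by the gem-dimethyl group and is established also for ethers with a para acceptor such as 4-cyanophenyl. No stereocentre remains, since the sp3 carbon of 16 is lost on enolisation and C2 carries two methyl groups. The step needs ring D to form on ring B alone and at one ortho carbon only: the propargyl group can sit only on the oxygen that was the single free phenol of 13, and C3' bears flavone 2, so a shift to that crowded carbon leads to a dienone that cannot enolise and reverts. The benzylated phloroglucinol rings, the most nucleophilic sites of the molecule, take no part in a concerted neutral pathway, and benzyl ethers and pyranones tolerate the weakly basic medium.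

Step 12
Reactants: 19 5,7-bis(benzyloxy)-8-{6-[5,7-bis(benzyloxy)-4-oxo-4H-chromen-2-yl]-2,2-dimethyl-2H-chromen-8-yl}-2-[4-(benzyloxy)phenyl]-4H-chromen-4-one
Product: 21 8-[6-(5,7-dihydroxy-4-oxo-4H-chromen-2-yl)-2,2-dimethyl-3,4-dihydro-2H-chromen-8-yl]-5,7-dihydroxy-2-(4-hydroxyphenyl)-4H-chromen-4-one (CNP0127025.0), via pentabenzyl chroman 20 (not isolated)
Conditions: H2 (1 atm), 10% Pd/C, THF-MeOH (1:1), rt
Reagents that add atoms: none
Why: Heterogeneous catalytic hydrogenation should first saturate the styrene-type C3=C4 bond of ring D and then hydrogenolyse the five aryl benzyl ethers, while the flavone C2=C3 bonds, being part of vinylogous esters, are known to persist at one atmosphere and room temperature.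

**Compound list**
1 | 2,4,6-trihydroxyacetophenone | CC(=O)c1c(O)cc(O)cc1O | starting material
2 | 1-[2,4-bis(benzyloxy)-6-hydroxyphenyl]ethanone | CC(=O)c1c(O)cc(OCc2ccccc2)cc1OCc1ccccc1 | intermediate
3 | 1-[4,6-bis(benzyloxy)-2-hydroxy-3-iodophenyl]ethanone | CC(=O)c1c(O)c(I)c(OCc2ccccc2)cc1OCc1ccccc1 | intermediate
4 | methyl 4-(benzyloxy)benzoate | COC(=O)c1ccc(OCc2ccccc2)cc1 | starting material
5 | 1-[4,6-bis(benzyloxy)-2-hydroxy-3-iodophenyl]-3-[4-(benzyloxy)phenyl]propane-1,3-dione | O=C(CC(=O)c1ccc(OCc2ccccc2)cc1)c1c(O)c(I)c(OCc2ccccc2)cc1OCc1ccccc1 | intermediate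
6 | 5,7-bis(benzyloxy)-2-[4-(benzyloxy)phenyl]-8-iodo-4H-chromen-4-one | O=c1cc(-c2ccc(OCc3ccccc3)cc2)oc2c(I)c(OCc3ccccc3)cc(OCc3ccccc3)c12 | intermediate
7 | methyl 4-hydroxy-3-iodobenzoate | COC(=O)c1ccc(O)c(I)c1 | starting material
8 | methyl 3-iodo-4-(methoxymethoxy)benzoate | COCOc1ccc(cc1I)C(=O)OC | intermediate
9 | methyl 4-(methoxymethoxy)-3-(4,4,5,5-tetramethyl-1,3,2-dioxaborolan-2-yl)benzoate | COCOc1ccc(cc1B1OC(C)(C)C(C)(C)O1)C(=O)OC | intermediate
10 | methyl 3-{5,7-bis(benzyloxy)-2-[4-(benzyloxy)phenyl]-4-oxo-4H-chromen-8-yl}-4-(methoxymethoxy)benzoate | COCOc1ccc(cc1-c1c(OCc2ccccc2)cc(OCc2ccccc2)c2c(=O)cc(-c3ccc(OCc4ccccc4)cc3)oc12)C(=O)OC | intermediate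
11 | 1-[2,4-bis(benzyloxy)-6-hydroxyphenyl]-3-(3-{5,7-bis(benzyloxy)-2-[4-(benzyloxy)phenyl]-4-oxo-4H-chromen-8-yl}-4-(methoxymethoxy)phenyl)propane-1,3-dione | COCOc1ccc(cc1-c1c(OCc2ccccc2)cc(OCc2ccccc2)c2c(=O)cc(-c3ccc(OCc4ccccc4)cc3)oc12)C(=O)CC(=O)c1c(O)cc(OCc2ccccc2)cc1OCc1ccccc1 | intermediate
12 | 4'-O-(methoxymethyl)-5,7,5'',7'',4'''-penta-O-benzylamentoflavone (not isolated) | COCOc1ccc(cc1-c1c(OCc2ccccc2)cc(OCc2ccccc2)c2c(=O)cc(-c3ccc(OCc4ccccc4)cc3)oc12)-c1cc(=O)c2c(OCc3ccccc3)cc(OCc3ccccc3)cc2o1 | intermediate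
13 | 5,7,5'',7'',4'''-penta-O-benzylamentoflavone (free 4'-OH) | Oc1ccc(cc1-c1c(OCc2ccccc2)cc(OCc2ccccc2)c2c(=O)cc(-c3ccc(OCc4ccccc4)cc3)oc12)-c1cc(=O)c2c(OCc3ccccc3)cc(OCc3ccccc3)cc2o1 | intermediate
14 | 3-chloro-3-methylbut-1-yne | CC(C)(Cl)C#C | starting material
15 | 4'-O-(2-methylbut-3-yn-2-yl)-5,7,5'',7'',4'''-penta-O-benzylamentoflavone (key-step precursor) | C#CC(C)(C)Oc1ccc(cc1-c1c(OCc2ccccc2)cc(OCc2ccccc2)c2c(=O)cc(-c3ccc(OCc4ccccc4)cc3)oc12)-c1cc(=O)c2c(OCc3ccccc3)cc(OCc3ccccc3)cc2o1 | intermediate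
16 | 6-(3-methylbuta-1,2-dienyl)cyclohexa-2,4-dienone form of ring B, flavone 2 at C2 and flavone 1 at C4 of the dienone, racemic at C6 (not isolated) | CC(C)=C=CC1C=C(C=C(C1=O)c1c(OCc2ccccc2)cc(OCc2ccccc2)c2c(=O)cc(-c3ccc(OCc4ccccc4)cc3)oc12)c1cc(=O)c2c(OCc3ccccc3)cc(OCc3ccccc3)cc2o1 | intermediate
17 | 5'-(3-methylbuta-1,2-dienyl)-5,7,5'',7'',4'''-penta-O-benzylamentoflavone, free 4'-OH (not isolated) | CC(C)=C=Cc1cc(cc(c1O)-c1c(OCc2ccccc2)cc(OCc2ccccc2)c2c(=O)cc(-c3ccc(OCc4ccccc4)cc3)oc12)-c1cc(=O)c2c(OCc3ccccc3)cc(OCc3ccccc3)cc2o1 | intermediate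
18 | (Z)-6-(3-methylbut-2-enylidene)cyclohexa-2,4-dienone form of ring B (ortho-quinone methide, not isolated) | CC(C)=C/C=C1/C=C(C=C(C1=O)c1c(OCc2ccccc2)cc(OCc2ccccc2)c2c(=O)cc(-c3ccc(OCc4ccccc4)cc3)oc12)c1cc(=O)c2c(OCc3ccccc3)cc(OCc3ccccc3)cc2o1 | intermediate
19 | 5,7-bis(benzyloxy)-8-{6-[5,7-bis(benzyloxy)-4-oxo-4H-chromen-2-yl]-2,2-dimethyl-2H-chromen-8-yl}-2-[4-(benzyloxy)phenyl]-4H-chromen-4-one (key-step product) | CC1(C)C=Cc2cc(cc(c2O1)-c1c(OCc3ccccc3)cc(OCc3ccccc3)c3c(=O)cc(-c4ccc(OCc5ccccc5)cc4)oc13)-c1cc(=O)c2c(OCc3ccccc3)cc(OCc3ccccc3)cc2o1 | intermediate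
20 | 3,4-dihydro derivative of 19 (pentabenzyl chroman, not isolated) | CC1(C)CCc2cc(cc(c2O1)-c1c(OCc3ccccc3)cc(OCc3ccccc3)c3c(=O)cc(-c4ccc(OCc5ccccc5)cc4)oc13)-c1cc(=O)c2c(OCc3ccccc3)cc(OCc3ccccc3)cc2o1 | intermediate
21 | 8-[6-(5,7-dihydroxy-4-oxo-4H-chromen-2-yl)-2,2-dimethyl-3,4-dihydro-2H-chromen-8-yl]-5,7-dihydroxy-2-(4-hydroxyphenyl)-4H-chromen-4-one (CNP0127025.0) | CC1(C)CCc2cc(-c3cc(=O)c4c(O)cc(O)cc4o3)cc(-c3c(O)cc(O)c4c(=O)cc(-c5ccc(O)cc5)oc34)c2O1 | target

**Totals and risks**
Total step count: 12. Longest linear sequence: 10 steps (1, 2, 3, 4, 7, 8, 9, 10, 11, 12).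

Step 11. Ring B carries a para acceptor, so the [3,3] shift may need a temperature at which benzyl groups start to migrate or cleave. The shift may also leak to the substituted ortho carbon, where the allenyl dienone could be trapped by an intramolecular Diels-Alder reaction before it reverts.
- The fallback sets out from 15 and replaces the propargyl cascade by an allyl Claisen rearrangement followed by an ionic ring closure.
- Semihydrogenation of the alkyne (H2, Pd/CaCO3 poisoned with Pb(OAc)2, quinoline, EtOAc) should give the 1,1-dimethylallyl ether F1.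
- Aromatic Claisen rearrangement of F1 in xylene at about 130 °C, well below the temperature of step 11, should move the group to the same free ortho carbon with allyl inversion and give the ortho-prenylphenol F2.
- Catalytic p-TsOH in CH2Cl2 should close ring D by Markovnikov hydroalkoxylation.
- This comes back to the route at 20, which is then debenzylated under the conditions of step 12 to give 21.

Step 8. The donor-substituted benzoate may be acylating too slowly for the intermolecular condensation. Self-condensation of the ketone and attack of liberated methoxide on the pyranone of flavone 2 could then consume material.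
- The fallback sets out from 10 and makes the C-acylation intramolecular.
- Saponification (LiOH, THF-MeOH-H2O, rt) should give the biaryl carboxylic acid F3.
- Steglich esterification of F3 with phenol 2 (EDC·HCl, DMAP, CH2Cl2) should give the aryl ester F4.
- Baker-Venkataraman O-to-C acyl migration (t-BuOK, THF, 0 °C to rt) comes back to the route at 11.

Step 7. Transmetalation to the palladium centre at the doubly flanked C8 may be slow, so protodeboronation of the boronate and hydrodeiodination of the iodide could outrun the coupling.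
- The fallback sets out from 6 and reverses the polarity of the partners.
- LiCl-mediated insertion of zinc dust (Zn, LiCl, THF, 50 °C), which tolerates the enone, should give the flavon-8-ylzinc iodide F5.
- Negishi coupling of F5 with aryl iodide 8 (Pd2(dba)3, RuPhos, THF, 60 °C), whose ester-bearing ring adds readily to palladium, comes back to the route at 10.

**Further compounds**
F1 | step 11 | 4'-O-(2-methylbut-3-en-2-yl)-5,7,5'',7'',4'''-penta-O-benzylamentoflavone | C=CC(C)(C)Oc1ccc(cc1-c1c(OCc2ccccc2)cc(OCc2ccccc2)c2c(=O)cc(-c3ccc(OCc4ccccc4)cc3)oc12)-c1cc(=O)c2c(OCc3ccccc3)cc(OCc3ccccc3)cc2o1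
F2 | step 11 | 5'-(3-methylbut-2-enyl)-5,7,5'',7'',4'''-penta-O-benzylamentoflavone (free 4'-OH) | CC(C)=CCc1cc(cc(c1O)-c1c(OCc2ccccc2)cc(OCc2ccccc2)c2c(=O)cc(-c3ccc(OCc4ccccc4)cc3)oc12)-c1cc(=O)c2c(OCc3ccccc3)cc(OCc3ccccc3)cc2o1
F3 | step 8 | 3-{5,7-bis(benzyloxy)-2-[4-(benzyloxy)phenyl]-4-oxo-4H-chromen-8-yl}-4-(methoxymethoxy)benzoic acid | COCOc1ccc(cc1-c1c(OCc2ccccc2)cc(OCc2ccccc2)c2c(=O)cc(-c3ccc(OCc4ccccc4)cc3)oc12)C(=O)O
F4 | step 8 | 2-acetyl-3,5-bis(benzyloxy)phenyl 3-{5,7-bis(benzyloxy)-2-[4-(benzyloxy)phenyl]-4-oxo-4H-chromen-8-yl}-4-(methoxymethoxy)benzoate | COCOc1ccc(cc1-c1c(OCc2ccccc2)cc(OCc2ccccc2)c2c(=O)cc(-c3ccc(OCc4ccccc4)cc3)oc12)C(=O)Oc1cc(OCc2ccccc2)cc(OCc2ccccc2)c1C(C)=O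
F5 | step 7 | {5,7-bis(benzyloxy)-2-[4-(benzyloxy)phenyl]-4-oxo-4H-chromen-8-yl}zinc iodide | O=c1cc(-c2ccc(OCc3ccccc3)cc2)oc2c([Zn]I)c(OCc3ccccc3)cc(OCc3ccccc3)c12
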